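**Retrosynthetic overview**
1. The enol ester C–O bond is cut first: target 7 ⇒ enolate of aryl 1,2-diketone 4 + 3-methylbutanoyl chloride 5 (4 has a single enolisable position, the isopropyl CH).
2. Diketone 4 ⇒ oxidation of the benzylic α-CH2 of isomeranzin 3 (Riley oxidation).
3. Isomeranzin 3 ⇒ Meinwald rearrangement of (±)-meranzin 2 ⇒ epoxidation of osthole 1.
4. No ring of the target is built: the coumarin bicycle is bought intact in osthole; the only ring formed is the transient oxirane of 2 (made in step 1, opened in step 2).

Assumption: the target has no stereocentre and its only acyclic C=C carries two identical methyl groups, so it is achiral with no E/Z isomerism; "single enantiomer" needs no stereocontrol, and osthole is taken as a commercial starting material.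

**Step 1**
Reactants: 1 osthole (7-methoxy-8-(3-methylbut-2-en-1-yl)-2H-chromen-2-one)
Product: 2 (±)-meranzin (8-[(3,3-dimethyloxiran-2-yl)methyl]-7-methoxy-2H-chromen-2-one, racemic at the oxirane CH)
Conditions: mCPBA (1.1 equiv), CH2Cl2, 0 °C → rt
Reagents that add atoms: mCPBA (3-chloroperoxybenzoic acid), O=C(OO)c1cccc(Cl)c1
Why: Prilezhaev epoxidation is selective for the electron-rich trisubstituted prenyl alkene over the electron-poor coumarin C3=C4, and the single new stereocentre is formed racemic and erased in step 2.

**Step 2**
Reactants: 2 (±)-meranzin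
Product: 3 isomeranzin (7-methoxy-8-(3-methyl-2-oxobutyl)-2H-chromen-2-one)
Conditions: BF3·OEt2 (0.3 equiv), CH2Cl2, −20 → 0 °C
Reagents that add atoms: none
Why: Meinwald rearrangement, in which Lewis-acid opening of the epoxide at the tertiary carbon is followed by a 1,2-hydride shift to give the ketone ArCH2–CO–CHMe2, with no stereocentre remaining.

**Step 3**
Reactants: 3 isomeranzin
Product: 4 1-(7-methoxy-2-oxo-2H-chromen-8-yl)-3-methylbutane-1,2-dione
Conditions: SeO2 (1.5 equiv), 1,4-dioxane/H2O (20:1), 100 °C
Reagents that add atoms: selenium dioxide, O=[Se]=O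
Why: Riley oxidation converts the CH2 activated by both the aryl ring and the ketone into a carbonyl (deoxybenzoin → benzil type), and the coumarin lactone and its C3=C4 bond tolerate SeO2.

**Step 4**
Reactants: 4 1-(7-methoxy-2-oxo-2H-chromen-8-yl)-3-methylbutane-1,2-dione; 5 3-methylbutanoyl chloride (isovaleryl chloride)
Product: 7 Exotimarin H (1-(7-methoxy-2-oxo-2H-chromen-8-yl)-3-methyl-1-oxobut-2-en-2-yl 3-methylbutanoate), via potassium enolate 6 (not isolated)
Conditions: KHMDS (1.05 equiv), THF, −78 °C; then 5 (1.2 equiv), −78 → 0 °C; aq NH4Cl quench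
Reagents that add atoms: 3-methylbutanoyl chloride (compound 5), CC(C)CC(Cl)=O
Why: Enolate O-acylation, since the diketone can only deprotonate at the isopropyl CH and the resulting fully substituted enolate carbon is too hindered for C-acylation, so the acid chloride reacts at oxygen to give the enol ester (no stereocentre or E/Z element is created).

**Compound list**
1 | osthole, 7-methoxy-8-(3-methylbut-2-en-1-yl)-2H-chromen-2-one | COc1ccc2ccc(=O)oc2c1CC=C(C)C | starting material
2 | (±)-meranzin, 8-[(3,3-dimethyloxiran-2-yl)methyl]-7-methoxy-2H-chromen-2-one (racemic) | COc1ccc2ccc(=O)oc2c1CC1OC1(C)C | intermediate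
3 | isomeranzin, 7-methoxy-8-(3-methyl-2-oxobutyl)-2H-chromen-2-one | COc1ccc2ccc(=O)oc2c1CC(=O)C(C)C | intermediate
4 | 1-(7-methoxy-2-oxo-2H-chromen-8-yl)-3-methylbutane-1,2-dione | COc1ccc2ccc(=O)oc2c1C(=O)C(=O)C(C)C | intermediate
5 | 3-methylbutanoyl chloride (isovaleryl chloride) | CC(C)CC(Cl)=O | starting material
6 | potassium 1-(7-methoxy-2-oxo-2H-chromen-8-yl)-3-methyl-1-oxobut-2-en-2-olate (not isolated) | COc1ccc2ccc(=O)oc2c1C(=O)C([O-])=C(C)C.[K+] | intermediate
7 | Exotimarin H, 1-(7-methoxy-2-oxo-2H-chromen-8-yl)-3-methyl-1-oxobut-2-en-2-yl 3-methylbutanoate (achiral) | COc1ccc2ccc(=O)oc2c1C(=O)C(OC(=O)CC(C)C)=C(C)C | target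

**Total step count:** 4
**Longest linear sequence:** 4 steps (1 → 2 → 3 → 4 → 7)

**Three steps most likely to fail** (most risky first: step 3, then step 4, then step 2)

Step 2 (Meinwald rearrangement): the tertiary cation may instead lose a proton to the allylic alcohol, undergo benzyl migration to an aldehyde, or be trapped as a fluorohydrin. The fallback sets out from 2 and comes back at 3. It makes the elimination pathway deliberate: epoxide 2 is isomerised with Al(OiPr)3 in refluxing toluene to the allylic alcohol (±)-auraptenol F1. F1 is then converted into ketone 3 by a transition-metal redox isomerisation of the allylic alcohol (RuCl2(PPh3)3 cat., toluene, 80–100 °C), replacing the cationic hydride shift by a metal-hydride 1,3-H shift.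

Step 3 (Riley oxidation): SeO2 may also attack the isopropyl CH, before or after diketone formation, or give incomplete conversion. The fallback sets out from 3 and comes back at 4. Isomeranzin 3 is nitrosated with isoamyl nitrite and TMSCl in CH2Cl2 (−20 °C → rt); only the benzylic CH2 can give a stable oxime, so this yields the α-hydroxyimino ketone F2. F2 is then deoximated by transoximation with aqueous formaldehyde/HCl in THF at rt to release diketone 4.

Step 4 (enolate O-acylation): the strongly basic enolate 6 may undergo aldol-type self-condensation with unreacted diketone, attack the coumarin, or partly C-acylate. The fallback sets out from 4 and comes back at 7. Diketone 4 is soft-enolised with TMSOTf/Et3N in CH2Cl2 at 0 °C to the trimethylsilyl enol ether F3, which is isolated. F3 is then treated with anhydrous CsF and acid chloride 5 in MeCN at 0 °C → rt, so that fluoride unmasks the enolate only in the presence of the acylating agent and O-acylation gives 7 without a free strong base.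

**Further compounds**
F1 | step 2 | (±)-auraptenol, 8-(2-hydroxy-3-methylbut-3-en-1-yl)-7-methoxy-2H-chromen-2-one (racemic) | COc1ccc2ccc(=O)oc2c1CC(O)C(C)=C
F2 | step 3 | 8-[1-(hydroxyimino)-3-methyl-2-oxobutyl]-7-methoxy-2H-chromen-2-one (oxime E/Z mixture) | COc1ccc2ccc(=O)oc2c1C(=NO)C(=O)C(C)C
F3 | step 4 | 7-methoxy-8-{3-methyl-2-[(trimethylsilyl)oxy]but-2-enoyl}-2H-chromen-2-one | COc1ccc2ccc(=O)oc2c1C(=O)C(O[Si](C)(C)C)=C(C)C
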